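## Structural features

The target 12 is a flavone: a benzopyran-4-one (ring A fused to ring C at C4a–C8a) that carries a 2,5-dihydroxyphenyl ring B on C2 through the C2–C1' single bond. Ring A is fully substituted, with OH on C5, OMe on C6, C7 and C8, O1 on C8a and the carbonyl carbon C4 on C4a. There is no stereocenter, so nothing has to be set or relayed. The fragile parts are the hydroquinone ring B (easily oxidized to a quinone, above all in base), the pyranone ring (opened by hot strong alkali) and the C6 methyl ether next to the chelated 5-OH (prone to Lewis-acid cleavage). The real difficulty is the hexasubstituted ring A: five contiguous oxygens must be placed, exactly one of the four on C5–C8 must stay unmethylated, and ring B must stay reduced to the end. The key step exploits the 1,3,5-relationship of the oxygens on C5, C7 and C8a, a phloroglucinol pattern with two further oxygens on C6 and C8, which is the Claisen fold of a six-carbon triketide chain that already carries methoxy groups on C4 and C6. The fold gives a ring with a local mirror plane through C4a and C7, so the later annulation of ring C can give only one isomer and the C7 hydroxyl differs from the C5 hydroxyl by chelation alone.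

## Logic of the disconnections

12 ⇒ 11. The two O–CH2Ph bonds on O2' and O5' are cut. The free hydroquinone is the most oxidizable part of the molecule and its hydroxyls would compete in every base-mediated step, so ring B is carried as a diether. The forward step must be neutral and reductive and must spare C2=C3 and the three aryl methyl ethers.

11 ⇒ 10. The O7–CH3 bond is cut. In 10 the 7-OH is free and acidic while the 5-OH is hydrogen-bonded to the C4 carbonyl, so the two can be told apart. The gain is that ring A of 10 maps onto a symmetric triol. The forward step must stop at mono-alkylation.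

10 ⇒ 5 + 8 (through 9). C4a–C4 and O1–C2 of ring C are cut. Triol 5 has a single ring CH flanked by two equivalent hydroxyls, so acylation there and closure through either neighbour can lead to one flavone only. The molecule falls into a ring A piece and a ring B piece of similar size. The forward step must acylate at carbon and close in the chromone sense, without acid that would favour a coumarin or attack the benzyl ethers.

8 ⇒ 7. The bond between the future C3 and C4 is cut, that is, the bond from the methyl carbon of the ketone to the ester carbonyl. This reduces the three-carbon unit to an aryl methyl ketone and a carbonate ester. The forward step needs a fully protected ring B, because free phenols would consume the base.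

7 ⇒ 6. The two benzyl–oxygen bonds are cut, which leads to a commercial dihydroxy ketone. The forward step must also alkylate the hydrogen-bonded ortho hydroxyl.

5 ⇒ 3 (through 4). The C5–C6 bond of ring A (equivalent to C8–C8a) is cut, which is the bond between C6 and C1 of the chain of 3. This is the strategic cut: an aromatic ring with five oxygens becomes an acyclic ester in which all five oxygens and both methyl ethers are already in place. The forward step must cyclize through carbon and not through oxygen, and the electron-rich product must be kept from air.

3 ⇒ 1 + 2. The C4–C5 bond of the chain is cut. Both halves are methoxyacetyl-derived units: C4 is the γ-carbon of β-keto ester 1 and can be made nucleophilic as its dianion, and C5 comes from amide 2 at the ketone oxidation level. Two commercial compounds give 3 in one step. The forward step needs γ-selectivity and an acyl donor that cannot add twice.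

## Other disconnections considered

Alternative 1: The cut runs through ring C at C8a–O1, C4a–C4 and O1–C2, so that ring A enters as an aryne and the C2–C3–C4 unit with ring B as an arylpropiolic acid.
- Forward key step: fluoride (CsF) would release the symmetric tetramethoxy aryne from 2,3,4,5-tetramethoxy-6-(trimethylsilyl)phenyl trifluoromethanesulfonate A1. The carboxylate oxygen of 3-[2,5-bis(benzyloxy)phenyl]prop-2-ynoic acid A2 adds to it, the aryl anion takes over the acyl group in a four-centre shift, and the phenoxide closes onto the ynone in a 6-endo-dig manner. The product would be 2-[2,5-bis(benzyloxy)phenyl]-5,6,7,8-tetramethoxy-4H-chromen-4-one A3.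
- In its favour: three bonds and ring C form in one flask, the symmetric aryne raises no regiochemical question, and all four ring A oxygens are in place, so no selective O-methylation is needed. Insertion of arynes into carboxylic acids followed by ynone closure is a known way to flavones.
- Against it here: A1 is a hexasubstituted benzene that needs a sequence of its own (halogenation, phenol formation, silyl migration, triflation). An aryne flanked by two methoxy groups and carrying four donors is hindered and less electrophilic. A2 needs about three steps. The closure could leak to the 5-exo mode. A3 still requires cleavage of the C5 methyl ether beside three others.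
- Comparison, structure: the alternative differentiates O5 at the end by chelation-controlled demethylation, where the chosen plan differentiates O7 in 10 by acidity. The alternative is the better here in that one Lewis-acid operation could remove the C5 methyl and both benzyl groups of A3 together.
- Comparison, mechanism: its key step has closer precedent than the fold of the untested methoxylated triketide 3, which is a point for the alternative.
- Comparison, step economy: the chosen plan is ahead, at seven operations against an estimated ten, with a comparable longest linear sequence.

Alternative 2: The cut removes ring B; C1'–C2', C2'–C3' and C5'–C6' are formed last on a finished chromone.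
- Forward key step: the Fischer carbene pentacarbonyl[methoxy(vinyl)carbene]chromium A5, of formula (CO)5Cr=C(OMe)CH=CH2, would react with 2-ethynyl-5,6,7,8-tetramethoxy-4H-chromen-4-one A4 in a Dötz benzannulation. Alkyne insertion into the chromium–carbon double bond of A5, CO insertion to a vinylketene and electrocyclization would give 2-(2-hydroxy-5-methoxyphenyl)-5,6,7,8-tetramethoxy-4H-chromen-4-one A6, with the larger alkyne substituent next to the new phenol.
- In its favour: ring B is made with both oxygens placed and the 2'-OH free, without protecting groups, and the regiochemistry is dictated by the terminal alkyne.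
- Against it here: A5 is a stoichiometric chromium carbonyl reagent. A4 is an electron-poor alkyne conjugated to a Michael-accepting pyranone, a poor electronic match that could divert to cyclopentannulation or furan formation. A4 needs about five steps. A6 still has methyl ethers on O5' and O5 to be removed beside those on C6–C8; the O5' ether can only go by oxidation of ring B to the quinone and reduction, which endangers the electron-rich ring A.
- Comparison, structure: the alternative is the better in protecting-group economy for ring B.
- Comparison, mechanism: both key steps are known reaction types on untested substrates and are equal in that respect, but the electronic mismatch of A4 is judged the more serious risk.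
- Comparison, step economy: the alternative is longer (about ten linear operations) and leaves chromium waste, so the chosen plan is ahead.

Alternative 3: The cut is O1–C8a alone; ring C is closed by an oxygen nucleophile onto an oxidized ring A.
- Forward key step: 1-[2,5-bis(benzyloxy)phenyl]-3-(2,5-dihydroxy-3,4-dimethoxyphenyl)propane-1,3-dione A7 would be oxidized at a carbon anode to 2-{3-[2,5-bis(benzyloxy)phenyl]-3-oxopropanoyl}-5,6-dimethoxycyclohexa-2,5-diene-1,4-dione A8. In A8 the enol oxygen of the diketone adds to the quinone carbon next to the acyl group (6-endo-trig), and tautomerization would give 2-[2,5-bis(benzyloxy)phenyl]-5,8-dihydroxy-6,7-dimethoxy-4H-chromen-4-one A9.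
- In its favour: electrons are the only oxidant, the step runs at room temperature, and ring A comes from an aromatic precursor. A9 has one chelated and one free hydroxyl, so methylation at O8 would lead straight to 11.
- Against it here: A9 is a more electron-rich hydroquinone than A7 and should be oxidized at lower potential, so over-oxidation of the new ring A would have to be countered by charge control or a reductive work-up. The dialkoxyarene ring B is also oxidizable. A7 requires a ring A acetophenone with free hydroquinone hydroxyls and a diketone synthesis that probably needs extra protection.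
- Comparison, structure: both plans end with methylation of the one unchelated hydroxyl and hydrogenolysis; they are equal here.
- Comparison, mechanism: the alternative is the better in mildness (no strong base, no 240 °C step). The chosen plan is the better in chemoselectivity, since none of its steps applies an oxidant to the electron-rich rings.
- Comparison, step economy: an estimated seven to nine steps against seven, so equal or slightly behind.

Key step: step 2

Remark: 3 and 4 are drawn in their keto forms although both should be largely enolized; 1, 2, 6, benzyl bromide, diethyl carbonate and iodomethane are taken as commercial.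

## Route

Step 1
Reactants: 1 methyl 4-methoxy-3-oxobutanoate; 2 N,2-dimethoxy-N-methylacetamide
Product: 3 methyl 4,6-dimethoxy-3,5-dioxohexanoate (racemic at C4, enolized)
Conditions: 1 (1.2 equiv), LiN(i-Pr)2 (2.5 equiv), THF, −78 to 0 °C; then 2, −78 to 0 °C; aq. HCl to pH 3
Reagents that add atoms: none
Why: γ-Acylation of a β-keto ester dianion by an N-methoxy-N-methyl amide: the second deprotonation takes place at C4, which is the more reactive carbanion, and the chelated tetrahedral adduct should survive until the acid quench, so that neither double addition nor proton exchange with the more acidic product interferes. The new stereocenter at C4 is not controlled and is lost in step 2.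

Step 2
Reactants: 3 methyl 4,6-dimethoxy-3,5-dioxohexanoate
Product: 5 2,4-dimethoxybenzene-1,3,5-triol, via 2,4-dimethoxycyclohexane-1,3,5-trione 4 (not isolated)
Conditions: NaOMe (4 equiv), anhydrous MeOH, sealed tube, 120 °C, Ar; then degassed 2 M HCl, 0 °C
Reagents that add atoms: none
Why: NaOMe deprotonates 3 at C2 and C4 and, in equilibrium, at the C6 methoxymethyl carbon; that C6 enolate adds to the C1 ester carbonyl, methoxide is expelled, and trione 4 enolizes to the aromatic triol 5, which is held as its phenoxide under the basic conditions. The closest known reaction is the base-induced Claisen cyclization of 3,5-dioxohexanoate esters to phloroglucinol, the laboratory counterpart of the polyketide fold; the methoxylated chain is a new substrate for this known reaction. The one ring is closed in a 6-exo-trig mode at the ester carbonyl, with the enolate double bond inside the forming ring (enolendo). No stereocenter is created and the one at C4 of 3 disappears on aromatization. The selectivity needed is carbon against oxygen cyclization: attack of the C5 enolate oxygen on the ester gives a 4-hydroxy-2-pyranone, but under anhydrous methoxide that lactone should reopen, whereas the Claisen product leaves the equilibrium as an aromatic phenoxide. C6 is the only carbon that can reach a carbonyl through a six-membered transition state, since closure from C2 or C4 would give four-membered rings, and its methoxy group should acidify the terminal CH2 inductively relative to the methyl group of the parent ester. Air must be excluded through the acidification because 5 is an electron-rich polyphenol.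

Step 3
Reactants: 6 1-(2,5-dihydroxyphenyl)ethanone
Product: 7 1-[2,5-bis(benzyloxy)phenyl]ethanone
Conditions: BnBr (2.5 equiv), K2CO3 (3 equiv), DMF, 70 °C
Reagents that add atoms: benzyl bromide, BrCc1ccccc1
Why: Williamson ether synthesis; the 5-OH should react readily and the hydrogen-bonded 2-OH needs the excess of reagent and the heat. Both phenols must be capped before the enolate chemistry of step 4 and the base of step 6.

Step 4
Reactants: 7 1-[2,5-bis(benzyloxy)phenyl]ethanone
Product: 8 ethyl 3-[2,5-bis(benzyloxy)phenyl]-3-oxopropanoate
Conditions: NaH (2.5 equiv), (EtO)2CO (3 equiv), toluene, reflux; aq. HCl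
Reagents that add atoms: diethyl carbonate, CCOC(=O)OCC
Why: Crossed Claisen condensation of the methyl ketone enolate with diethyl carbonate, which cannot enolize; irreversible deprotonation of the β-keto ester by NaH should drive it to completion.

Step 5
Reactants: 5 2,4-dimethoxybenzene-1,3,5-triol; 8 ethyl 3-[2,5-bis(benzyloxy)phenyl]-3-oxopropanoate
Product: 10 2-[2,5-bis(benzyloxy)phenyl]-5,7-dihydroxy-6,8-dimethoxy-4H-chromen-4-one, via acylphloroglucinol diketone 9 (not isolated)
Conditions: 5, 8 (1.5 equiv), neat, 240 °C (microwave or metal bath), Ar, 5–10 min, EtOH distilled off
Reagents that add atoms: none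
Why: Mentzer thermal chromone synthesis: loss of ethanol from 8 should give an aroylketene that acylates the only free ring carbon of 5 (directly or by O-acylation and thermal Fries shift) to diketone 9, which cyclodehydrates through either of the two equivalent flanking hydroxyls. Without acid the Pechmann closure to a 4-arylcoumarin is not expected, and the symmetry of 5 allows a single flavone.

Step 6
Reactants: 10 2-[2,5-bis(benzyloxy)phenyl]-5,7-dihydroxy-6,8-dimethoxy-4H-chromen-4-one
Product: 11 2-[2,5-bis(benzyloxy)phenyl]-5-hydroxy-6,7,8-trimethoxy-4H-chromen-4-one
Conditions: MeI (1.1 equiv), K2CO3 (1.2 equiv), acetone, rt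
Reagents that add atoms: iodomethane, CI
Why: Chelation-controlled selective O-alkylation: the 7-OH is a vinylogous carboxylic acid (conjugated with the C4 carbonyl) and not hydrogen-bonded, so one equivalent of K2CO3 should ionize it alone, while the 5-OH stays locked in its hydrogen bond to the C4 carbonyl. Ring B carries no free hydroxyl at this stage.

Step 7
Reactants: 11 2-[2,5-bis(benzyloxy)phenyl]-5-hydroxy-6,7,8-trimethoxy-4H-chromen-4-one
Product: 12 2-(2,5-dihydroxyphenyl)-5-hydroxy-6,7,8-trimethoxy-4H-chromen-4-one (5,2',5'-trihydroxy-6,7,8-trimethoxyflavone)
Conditions: H2 (1 atm), 10% Pd/C, EtOAc–MeOH, rt; filtration and concentration under Ar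
Reagents that add atoms: none
Why: Catalytic hydrogenolysis of benzyl aryl ethers; the C2=C3 bond of the pyranone is part of a vinylogous ester and should not be reduced at 1 atm, and the aryl methyl ethers are inert. Work-up under Ar protects the hydroquinone.

## Compound list

1 | methyl 4-methoxy-3-oxobutanoate | COCC(=O)CC(=O)OC | starting material
2 | N,2-dimethoxy-N-methylacetamide | COCC(=O)N(C)OC | starting material
3 | methyl 4,6-dimethoxy-3,5-dioxohexanoate (racemic at C4, keto form drawn) | COCC(=O)C(OC)C(=O)CC(=O)OC | intermediate
4 | 2,4-dimethoxycyclohexane-1,3,5-trione (mixture of stereoisomers and enol forms, not isolated) | COC1C(=O)CC(=O)C(OC)C1=O | intermediate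
5 | 2,4-dimethoxybenzene-1,3,5-triol | COc1c(O)cc(O)c(OC)c1O | intermediate
6 | 1-(2,5-dihydroxyphenyl)ethanone | CC(=O)c1cc(O)ccc1O | starting material
7 | 1-[2,5-bis(benzyloxy)phenyl]ethanone | CC(=O)c1cc(OCc2ccccc2)ccc1OCc1ccccc1 | intermediate
8 | ethyl 3-[2,5-bis(benzyloxy)phenyl]-3-oxopropanoate | CCOC(=O)CC(=O)c1cc(OCc2ccccc2)ccc1OCc1ccccc1 | intermediate
9 | 1-[2,5-bis(benzyloxy)phenyl]-3-(2,4,6-trihydroxy-3,5-dimethoxyphenyl)propane-1,3-dione (not isolated) | COc1c(O)c(OC)c(O)c(C(=O)CC(=O)c2cc(OCc3ccccc3)ccc2OCc2ccccc2)c1O | intermediate
10 | 2-[2,5-bis(benzyloxy)phenyl]-5,7-dihydroxy-6,8-dimethoxy-4H-chromen-4-one | COc1c(O)c(OC)c2oc(-c3cc(OCc4ccccc4)ccc3OCc3ccccc3)cc(=O)c2c1O | intermediate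
11 | 2-[2,5-bis(benzyloxy)phenyl]-5-hydroxy-6,7,8-trimethoxy-4H-chromen-4-one | COc1c(OC)c(OC)c2oc(-c3cc(OCc4ccccc4)ccc3OCc3ccccc3)cc(=O)c2c1O | intermediate
12 | 2-(2,5-dihydroxyphenyl)-5-hydroxy-6,7,8-trimethoxy-4H-chromen-4-one | COc1c(OC)c(O)c2c(=O)cc(-c3cc(O)ccc3O)oc2c1OC | target

## Step count and least certain steps

Total step count: 7. Longest linear sequence: 5 steps (steps 1, 2, 5, 6, 7; the ring B branch, steps 3, 4, 5, 6, 7, is equally long).

**Step 2 (key step).** The most likely failures are cyclization through oxygen to a pyranone that does not reopen, methoxide-induced retro-Claisen fragmentation of the 1,3-diketone, and air oxidation of the product during acidification. The cause is that the nucleophilic C6 is the least acidic carbon of the chain and that the ester is deactivated once C2 is deprotonated. The fallback builds ring A from an aromatic triol and brings in the two methoxy groups by substitution. It sets out from 8 and comes back to the route at 10. Compound 8 is condensed with commercial benzene-1,3,5-triol under the conditions of step 5 to give 2-[2,5-bis(benzyloxy)phenyl]-5,7-dihydroxy-4H-chromen-4-one F1. F1 is brominated at the two activated ring A positions with N-bromosuccinimide (2 equiv, DMF, 0 °C), which should give 2-[2,5-bis(benzyloxy)phenyl]-6,8-dibromo-5,7-dihydroxy-4H-chromen-4-one F2; the less activated ring B is expected to stay untouched at this stoichiometry. F2 is then subjected to copper-mediated methanolysis (CuBr, NaOMe, MeOH–DMF, reflux), which would replace both bromides and deliver 10.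

**Step 5.** The risks are thermal or oxidative degradation of 5 before acylation, migration or loss of a benzyl group at 240 °C, and closure in the coumarin sense. The fallback is a stepwise acylation and closure under mild conditions. It sets out from 5 and comes back at 10 by way of 9, which is isolated in this variant. Friedel–Crafts acetylation of 5 (AcOH, BF3·OEt2, 80 °C) should give 1-(2,4,6-trihydroxy-3,5-dimethoxyphenyl)ethanone F3. F3 is converted into its polyanion (LiN(SiMe3)2, 5 equiv, THF, −78 °C) and acylated at carbon with 2,5-bis(benzyloxy)benzoyl chloride F4 to give 9. F4 is prepared from the commercial acid with (COCl)2. Cyclodehydration of 9 (TsOH, toluene, reflux) gives 10.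

**Step 1.** The risks are incomplete γ-deprotonation because C4 carries a methoxy group, and proton transfer from 2 to the dianion in place of acylation. The fallback replaces the dianion by a neutral bis-silyl dienolate. It sets out from 1 and comes back at 3. Silylation of 1 (Me3SiCl, Et3N) gives methyl 4-methoxy-3-[(trimethylsilyl)oxy]but-2-enoate F5. F5 is deprotonated and silylated a second time (LiN(i-Pr)2, THF, −78 °C; Me3SiCl) to give 1,4-dimethoxy-1,3-bis[(trimethylsilyl)oxy]buta-1,3-diene F6. F6 is acylated at its terminal carbon with methoxyacetyl chloride (CH2Cl2, −78 to 20 °C) and gives 3 after hydrolytic work-up.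

**Step 6.** The risks are over-alkylation at O5 once excess base breaks the hydrogen bond, and slow alkylation of O7, which sits between two methoxy groups. The fallback gives up the selective alkylation and uses a selective dealkylation. It sets out from 10 and comes back at 12, so it replaces step 7 as well. Exhaustive methylation of 10 (Me2SO4, K2CO3, acetone, reflux) gives 2-[2,5-bis(benzyloxy)phenyl]-5,6,7,8-tetramethoxy-4H-chromen-4-one F7. F7 is the same compound as A3. F7 is then treated with BCl3 and pentamethylbenzene as cation scavenger (CH2Cl2, −78 to 0 °C), which should cleave the C5 methyl ether, activated by chelation of boron to the C4 carbonyl, together with both benzyl ethers and give 12. Time and equivalents are limited to spare the C6 methyl ether.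

## Further compounds

F1 | step 2 | 2-[2,5-bis(benzyloxy)phenyl]-5,7-dihydroxy-4H-chromen-4-one | O=c1cc(-c2cc(OCc3ccccc3)ccc2OCc2ccccc2)oc2cc(O)cc(O)c12
F2 | step 2 | 2-[2,5-bis(benzyloxy)phenyl]-6,8-dibromo-5,7-dihydroxy-4H-chromen-4-one | O=c1cc(-c2cc(OCc3ccccc3)ccc2OCc2ccccc2)oc2c(Br)c(O)c(Br)c(O)c12
F3 | step 5 | 1-(2,4,6-trihydroxy-3,5-dimethoxyphenyl)ethanone | COc1c(O)c(OC)c(O)c(C(C)=O)c1O
F4 | step 5 | 2,5-bis(benzyloxy)benzoyl chloride | O=C(Cl)c1cc(OCc2ccccc2)ccc1OCc1ccccc1
F5 | step 1 | methyl 4-methoxy-3-[(trimethylsilyl)oxy]but-2-enoate (mixture of geometric isomers) | COCC(O[Si](C)(C)C)=CC(=O)OC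
F6 | step 1 | 1,4-dimethoxy-1,3-bis[(trimethylsilyl)oxy]buta-1,3-diene (mixture of geometric isomers) | COC=C(O[Si](C)(C)C)C=C(OC)O[Si](C)(C)C
F7 | step 6 | 2-[2,5-bis(benzyloxy)phenyl]-5,6,7,8-tetramethoxy-4H-chromen-4-one | COc1c(OC)c(OC)c2c(=O)cc(-c3cc(OCc4ccccc4)ccc3OCc3ccccc3)oc2c1OC
A1 | alternative 1 | 2,3,4,5-tetramethoxy-6-(trimethylsilyl)phenyl trifluoromethanesulfonate | COc1c(OC)c(OC)c(OS(=O)(=O)C(F)(F)F)c([Si](C)(C)C)c1OC
A2 | alternative 1 | 3-[2,5-bis(benzyloxy)phenyl]prop-2-ynoic acid | OC(=O)C#Cc1cc(OCc2ccccc2)ccc1OCc1ccccc1
A3 | alternative 1 | 2-[2,5-bis(benzyloxy)phenyl]-5,6,7,8-tetramethoxy-4H-chromen-4-one | COc1c(OC)c(OC)c2c(=O)cc(-c3cc(OCc4ccccc4)ccc3OCc3ccccc3)oc2c1OC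
A4 | alternative 2 | 2-ethynyl-5,6,7,8-tetramethoxy-4H-chromen-4-one | C#Cc1cc(=O)c2c(OC)c(OC)c(OC)c(OC)c2o1
A5 | alternative 2 | pentacarbonyl[methoxy(vinyl)carbene]chromium, (CO)5Cr=C(OMe)CH=CH2 | COC(C=C)=[Cr](=C=O)(=C=O)(=C=O)(=C=O)=C=O
A6 | alternative 2 | 2-(2-hydroxy-5-methoxyphenyl)-5,6,7,8-tetramethoxy-4H-chromen-4-one | COc1ccc(O)c(c1)-c1cc(=O)c2c(OC)c(OC)c(OC)c(OC)c2o1
A7 | alternative 3 | 1-[2,5-bis(benzyloxy)phenyl]-3-(2,5-dihydroxy-3,4-dimethoxyphenyl)propane-1,3-dione | COc1c(O)cc(C(=O)CC(=O)c2cc(OCc3ccccc3)ccc2OCc2ccccc2)c(O)c1OC
A8 | alternative 3 | 2-{3-[2,5-bis(benzyloxy)phenyl]-3-oxopropanoyl}-5,6-dimethoxycyclohexa-2,5-diene-1,4-dione | COC1=C(OC)C(=O)C(C(=O)CC(=O)c2cc(OCc3ccccc3)ccc2OCc2ccccc2)=CC1=O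
A9 | alternative 3 | 2-[2,5-bis(benzyloxy)phenyl]-5,8-dihydroxy-6,7-dimethoxy-4H-chromen-4-one | COc1c(OC)c(O)c2c(=O)cc(-c3cc(OCc4ccccc4)ccc3OCc3ccccc3)oc2c1O
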